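**Plan**
1. Retrosynthetic cuts: the two acetate C–O bonds, then the C17–O bond (back to a C8 methyl), then the ring bonds C9–C10 and C4–C5, which unfold the decalin to all-E geranylgeranyl diphosphate.
2. Enabling feature: ring A (C1–C5, C10) and ring B (C5–C10) carry the C4 gem-dimethyl, the C10 methyl, a one-carbon branch on C8, the C7=C8 alkene and an intact E-C13=C14–C15–O tail. This is a head-to-tail tetraprenyl chain folded twice: C4–C5 and C9–C10 each join a tertiary cation site to a trisubstituted alkene, and C7=C8 marks where the C8 cation loses a proton.
3. Forward order: geranylgeraniol → chloride → diphosphate (the anchoring handle) → one enzymatic cation–olefin cascade that closes ring A and then ring B (the last ring), with a phosphatase removing the handle → acetate → allylic oxidation at C17 → acetate.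
4. Stereochemistry: C5, C9 and C10 all arise in the key step (relative configuration from the E alkenes in a chair–chair fold, absolute configuration from the enzyme pocket, normal labdane series); 13E is carried through from geranylgeraniol.

Key step: step 3

Remark: labdane numbering is used throughout; diphosphates 3 and 4 are drawn as free acids although they are handled as ammonium salts in buffer, and released phosphate is written as phosphoric acid.

Step 1
Reactants: 1 (2E,6E,10E)-geranylgeraniol
Product: 2 (2E,6E,10E)-geranylgeranyl chloride
Conditions: NCS, Me2S, CH2Cl2, −40 to 0 °C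
Reagents that add atoms: N-chlorosuccinimide, O=C1CCC(=O)N1Cl
Why: Corey–Kim chlorination, in which the alcohol adds to the chlorosulfonium salt and chloride displaces Me2SO at the primary allylic carbon (SN2), so the three E alkenes should stay in place and untransposed.

Step 2
Reactants: 2 (2E,6E,10E)-geranylgeranyl chloride
Product: 3 (2E,6E,10E)-geranylgeranyl diphosphate
Conditions: (n-Bu4N)3HP2O7, MeCN, rt; then cation exchange (NH4+ form, remaining tetrabutylammonium ions stay on the resin), cellulose chromatography
Reagents that add atoms: tris(tetra-n-butylammonium) hydrogen diphosphate, CCCC[N+](CCCC)(CCCC)CCCC.CCCC[N+](CCCC)(CCCC)CCCC.CCCC[N+](CCCC)(CCCC)CCCC.OP(=O)([O-])OP(=O)([O-])[O-]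
Why: SN2 displacement of a primary allylic chloride by the diphosphate anion, the standard construction of prenyl diphosphates; the diphosphate is the handle by which the cyclase binds and orients the chain.

Step 3
Reactants: 3 (2E,6E,10E)-geranylgeranyl diphosphate
Product: 5 (5S,9S,10S)-labda-7,13E-dien-15-ol, via labda-7,13E-dien-15-yl diphosphate 4 (not isolated)
Conditions: normal-series labda-7,13E-dienyl diphosphate synthase (a class 2 diterpene cyclase), MgCl2, HEPES pH 7.5, 30 °C; then alkaline phosphatase, pH 8.5, 37 °C; hexane extraction
Reagents that add atoms: none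
Why: The active-site general acid (aspartate of the DxDD motif) protonates C3 of the distal C3=C4 alkene of the chair–chair-folded chain, the C4 cation is captured by C5 of the C5=C10 alkene and the C10 cation by C9 of the C8=C9 alkene, and the C8 cation is quenched by loss of a C7 proton to give 4, whose diphosphate (not ionized by this enzyme class) is then hydrolysed at phosphorus by the phosphatase. The closest known reaction type is the protonation-initiated cation–olefin bicyclization carried out by copalyl diphosphate synthases, whose abiotic counterpart is the Brønsted-acid polyene cyclization. Ring A closes first (C4–C5 bond) and ring B last (C9–C10 bond), each by 6-endo-trig attack of a trisubstituted alkene on a tertiary cation through a chair. C5, C10 and C9 are set together: antiperiplanar addition across the two E alkenes gives the trans ring fusion (5α-H, 10β-CH3) and the equatorial 9β side chain, and the absolute sense comes from the enzyme pocket, which holds only the fold leading to the normal series. The step needs termination after two rings, proton loss from C7 rather than from C17 or C9 or capture by water, and no reaction of the C13=C14 alkene; the catalytic base sits next to C7, and the C13=C14 alkene is held away from the cation by the Mg2+-bound diphosphate and is inductively deactivated by it.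

Step 4
Reactants: 5 (5S,9S,10S)-labda-7,13E-dien-15-ol
Product: 6 (5S,9S,10S)-labda-7,13E-dien-15-yl acetate
Conditions: Ac2O, pyridine, DMAP (cat.), CH2Cl2, 0 °C to rt
Reagents that add atoms: acetic anhydride, CC(=O)OC(C)=O
Why: DMAP-catalysed acylation of a primary allylic alcohol; the acetate is required in the target and also deactivates the C13=C14 alkene for step 5.

Step 5
Reactants: 6 (5S,9S,10S)-labda-7,13E-dien-15-yl acetate
Product: 7 (5S,9R,10S)-17-hydroxylabda-7,13E-dien-15-yl acetate
Conditions: SeO2 (0.2 equiv), t-BuOOH, salicylic acid (cat.), CH2Cl2, rt
Reagents that add atoms: tert-butyl hydroperoxide, CC(C)(C)OO (terminal oxygen source); selenium dioxide, O=[Se]=O (catalytic oxygen carrier)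
Why: Riley-type allylic oxidation (ene reaction, then [2,3]-sigmatropic shift): selenium should add to the less substituted C7 of the electron-rich ring alkene (the C13=C14 alkene is deactivated by its allylic acetate), take hydrogen from the C8 methyl, which is the E-disposed and less hindered site compared with the tertiary C9–H, and the shift should return the C7=C8 alkene with oxygen on C17; no stereocentre is made or touched (the C9 descriptor changes only through priorities).

Step 6
Reactants: 7 (5S,9R,10S)-17-hydroxylabda-7,13E-dien-15-yl acetate
Product: 8 (5S,9R,10S)-labda-7,13E-diene-15,17-diyl diacetate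
Conditions: Ac2O, pyridine, DMAP (cat.), CH2Cl2, 0 °C to rt
Reagents that add atoms: acetic anhydride, CC(=O)OC(C)=O
Why: DMAP-catalysed acetylation of the primary allylic alcohol, which should give the target without touching the alkenes or stereocentres.

**Compound list**
1 | (2E,6E,10E)-geranylgeraniol (3,7,11,15-tetramethylhexadeca-2,6,10,14-tetraen-1-ol) | CC(C)=CCC/C(C)=C/CC/C(C)=C/CC/C(C)=C/CO | starting material
2 | (2E,6E,10E)-geranylgeranyl chloride | CC(C)=CCC/C(C)=C/CC/C(C)=C/CC/C(C)=C/CCl | intermediate
3 | (2E,6E,10E)-geranylgeranyl diphosphate (free acid drawn) | CC(C)=CCC/C(C)=C/CC/C(C)=C/CC/C(C)=C/COP(=O)(O)OP(=O)(O)O | intermediate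
4 | (5S,9S,10S)-labda-7,13E-dien-15-yl diphosphate (trans-decalin, 5α-H, 9α-H, 10β-CH3; free acid drawn; not isolated) | OP(=O)(O)OP(=O)(O)OC/C=C(\C)CC[C@H]1C(C)=CC[C@H]2C(C)(C)CCC[C@]12C | intermediate
5 | (5S,9S,10S)-labda-7,13E-dien-15-ol | OC/C=C(\C)CC[C@H]1C(C)=CC[C@H]2C(C)(C)CCC[C@]12C | intermediate
6 | (5S,9S,10S)-labda-7,13E-dien-15-yl acetate | CC(=O)OC/C=C(\C)CC[C@H]1C(C)=CC[C@H]2C(C)(C)CCC[C@]12C | intermediate
7 | (5S,9R,10S)-17-hydroxylabda-7,13E-dien-15-yl acetate | CC(=O)OC/C=C(\C)CC[C@H]1C(CO)=CC[C@H]2C(C)(C)CCC[C@]12C | intermediate
8 | (5S,9R,10S)-labda-7,13E-diene-15,17-diyl diacetate (CNP0257931.1) | CC(=O)OC/C=C(\C)CC[C@H]1C(COC(C)=O)=CC[C@H]2C(C)(C)CCC[C@]12C | target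

Total step count: 6. Longest linear sequence: 6 steps.

**Steps most likely to fail**

Step 5. The allylic oxidation may lose regiocontrol (attack at C9–H or C6–H, or on the side-chain alkene) or run on past the alcohol to the enal. The fallback sets out from 6 and comes back at 8. Ene-type allylic chlorination with HOCl generated from Ca(OCl)2 and CO2 in CH2Cl2/H2O at 0 °C should place chlorine on C7 of the ring alkene with loss of a C17 proton, giving 7α-chlorolabda-8(17),13E-dien-15-yl acetate F1. AgOAc in AcOH should then ionize the allylic chloride and deliver acetate to the primary C17 terminus of the allyl cation, restoring the C7=C8 alkene and giving 8 directly.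

Step 3. The terminating deprotonation may be imperfectly controlled (loss of a C17 proton or water capture at C8 competing with loss of the C7 proton), or turnover of the lipophilic substrate may be poor. The fallback sets out from 3 and comes back at 7. A normal-series copalyl diphosphate synthase (a class 2 diterpene cyclase that ends the same cascade at the exocyclic alkene) followed by phosphatase in the same pot should give (+)-copalyl diphosphate F2, not isolated, and then (+)-copalol F3. Acetylation gives (+)-copalyl acetate F4. Catalytic SeO2/t-BuOOH should oxidize the ring CH2 next to the exocyclic alkene to 7α-hydroxylabda-8(17),13E-dien-15-yl acetate F5. Ph3SiOReO3-catalysed 1,3-transposition of this allylic alcohol should move oxygen to C17 and the alkene into the ring, giving 7.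

Step 2. Solvolysis or elimination of the allylic chloride may compete with displacement, and the acid-labile allylic diphosphate may hydrolyse during ion exchange and chromatography. The fallback sets out from 1 and comes back at 3, bypassing 2. Direct phosphorylation of the alcohol with Cl3CCN and bis(triethylammonium) hydrogen phosphate in MeCN forms the P–O bond at the alcohol oxygen, so the allylic carbon is never an electrophile. It should proceed through geranylgeranyl monophosphate F6, which is phosphorylated again in the same flask to 3; 3 is then separated from the mono- and triphosphate by chromatography.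

**Further compounds**
F1 | step 5 | 7α-chlorolabda-8(17),13E-dien-15-yl acetate | CC(=O)OC/C=C(\C)CC[C@H]1C(=C)[C@H](Cl)C[C@H]2C(C)(C)CCC[C@]12C
F2 | step 3 | (+)-copalyl diphosphate, (5S,9S,10S)-labda-8(17),13E-dien-15-yl diphosphate (free acid drawn) | OP(=O)(O)OP(=O)(O)OC/C=C(\C)CC[C@H]1C(=C)CC[C@H]2C(C)(C)CCC[C@]12C
F3 | step 3 | (+)-copalol, (5S,9S,10S)-labda-8(17),13E-dien-15-ol | OC/C=C(\C)CC[C@H]1C(=C)CC[C@H]2C(C)(C)CCC[C@]12C
F4 | step 3 | (+)-copalyl acetate | CC(=O)OC/C=C(\C)CC[C@H]1C(=C)CC[C@H]2C(C)(C)CCC[C@]12C
F5 | step 3 | 7α-hydroxylabda-8(17),13E-dien-15-yl acetate | CC(=O)OC/C=C(\C)CC[C@H]1C(=C)[C@H](O)C[C@H]2C(C)(C)CCC[C@]12C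
F6 | step 2 | (2E,6E,10E)-geranylgeranyl monophosphate (free acid drawn) | CC(C)=CCC/C(C)=C/CC/C(C)=C/CC/C(C)=C/COP(=O)(O)O
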